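**Retrosynthetic overview**
- The strategy rests on ring B: it carries a single oxygen (C3', the ether oxygen of ring D), the ring D alkene carbon at C4' and the bond to C2 of ring C at C1'. A 3-hydroxyaryl precursor would be a weak nucleophile with two competing ortho carbons (C2' and C4').
- Rings B and D are therefore cut back to mirror-symmetric methyl 3,5-dioxocyclohexane-1-carboxylate and 3-methylbut-2-enal (Knoevenagel condensation, then oxa-6π electrocyclization). Ring B is aromatized afterwards by carbonyl reduction, dehydration and dehydrogenation.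
- Ring C is disconnected at O1–C2 and C3–OH (Algar–Flynn–Oyamada oxidation of a 2'-hydroxychalcone), then at Cα=Cβ (Claisen–Schmidt condensation of the ring B/D aldehyde with a ring A methyl ketone).
- Ring A is bought as 2,4,6-trihydroxyacetophenone. The C6 and C8 prenyl groups come from double C-alkylation with prenyl bromide, and the C5/C7 hydroxyls travel as MOM ethers.
- Order of ring formation: D (step 2), B as an arene (step 5), C (step 11); ring A is aromatic throughout.

Key step: step 2

Remark: the target is achiral; the stereocentres that appear on the way (C7 in 6 to 9, C5 in 7 and 8, C2/C3 in 18) are racemic and are all erased. The C3 hydroxyl is introduced oxidatively at the chalcone stage, so no C3–O protecting group has to be removed beside the acid-sensitive prenyl groups.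

**Route**

Step 1
Reactants: 1 3,5-dioxocyclohexane-1-carboxylic acid
Product: 3 methyl 3,5-dioxocyclohexane-1-carboxylate, via enol ether ester 2 (not isolated)
Conditions: MeOH, H2SO4 (cat.), reflux; then 1 M aq. HCl, THF, rt
Reagents that add atoms: methanol, CO; water, O
Why: Fischer esterification in methanol also converts the enolized dione into its methyl enol ether 2, a vinylogous ester that dilute aqueous acid should hydrolyse much faster than the methyl ester, so the one-flask sequence should deliver the free dione ester.

Step 2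
Reactants: 3 methyl 3,5-dioxocyclohexane-1-carboxylate; 4 3-methylbut-2-enal
Product: 6 methyl 2,2-dimethyl-5-oxo-5,6,7,8-tetrahydro-2H-chromene-7-carboxylate (racemic), via alkylidene dione 5 (not isolated)
Conditions: ethylenediammonium diacetate (10 mol%), CH2Cl2, rt
Reagents that add atoms: none
Why: The diammonium diacetate converts enal 4 into an iminium ion, which is attacked by the doubly activated C4 of dione 3; loss of the amine (Knoevenagel condensation) gives alkylidene dione 5, a 1-oxatriene. Thermal disrotatory oxa-6π electrocyclization then joins one carbonyl oxygen to the CMe2 terminus, so ring D (the 2H-pyran) closes in a six-atom pericyclic mode and the two skeletal bonds C4'–CH= and O–CMe2 are made in one flask. The closest known reaction type is the formal [3+3] annulation of cyclic 1,3-diketones with β,β-disubstituted enals under ammonium carboxylate catalysis. The only new stereocentre, the ester-bearing C7, lies outside the reacting array, forms racemic without any controlling element and is erased in step 5. The selectivity needed is a single orientation of ring D on the future ring B, and the mirror plane of 3 through C1 and C4 secures it, because both carbonyl oxygens and both closure modes are identical and the ester carbon must end up para to the new C–C bond. The geminal methyl groups of 4 should slow a second Michael addition of 3 to 5 and shift the oxatriene/2H-pyran equilibrium to the closed form.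

Step 3
Reactants: 6 methyl 2,2-dimethyl-5-oxo-5,6,7,8-tetrahydro-2H-chromene-7-carboxylate
Product: 7 methyl 5-hydroxy-2,2-dimethyl-5,6,7,8-tetrahydro-2H-chromene-7-carboxylate (cis and trans racemates)
Conditions: NaBH4, CeCl3·7H2O, MeOH, 0 °C; aq. NaHCO3 work-up, used crude
Reagents that add atoms: none
Why: Luche reduction should add hydride 1,2 to the cerium-activated vinylogous-ester carbonyl while the methyl ester is left alone at 0 °C, and the new carbinol centre C5 forms without useful control relative to C7, which does not matter because both centres are removed by step 5.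

Step 4
Reactants: 7 methyl 5-hydroxy-2,2-dimethyl-5,6,7,8-tetrahydro-2H-chromene-7-carboxylate
Product: 9 methyl 2,2-dimethyl-7,8-dihydro-2H-chromene-7-carboxylate (racemic), via allylic mesylate 8 (not isolated)
Conditions: MsCl, Et3N, CH2Cl2, 0 °C to rt
Reagents that add atoms: none
Why: Dehydration by sulfonylation and elimination should work because mesylate 8 ionizes readily to a cation stabilized by the enol-ether oxygen of ring D and triethylamine removes a C6 proton under anhydrous, base-buffered conditions that avoid hydrolytic opening of ring D, any double-bond isomer converging in step 5.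

Step 5
Reactants: 9 methyl 2,2-dimethyl-7,8-dihydro-2H-chromene-7-carboxylate
Product: 10 methyl 2,2-dimethyl-2H-chromene-7-carboxylate
Conditions: DDQ (1.1 equiv), toluene, rt
Reagents that add atoms: none
Why: Dehydrogenative aromatization with DDQ should proceed by hydride abstraction from allylic C8 (cation stabilized by the ether oxygen) and loss of the acidic C7 proton, which removes the last stereocentre, while the quaternary C2 of ring D cannot be oxidized further.

Step 6
Reactants: 10 methyl 2,2-dimethyl-2H-chromene-7-carboxylate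
Product: 11 (2,2-dimethyl-2H-chromen-7-yl)methanol
Conditions: i-Bu2AlH (2.5 equiv), CH2Cl2, −78 to 0 °C; aq. potassium sodium tartrate
Reagents that add atoms: none
Why: Hydride reduction of the aryl ester with excess i-Bu2AlH should stop cleanly at the benzylic alcohol and does not touch the styrene-type alkene of ring D.

Step 7
Reactants: 11 (2,2-dimethyl-2H-chromen-7-yl)methanol
Product: 12 2,2-dimethyl-2H-chromene-7-carbaldehyde
Conditions: MnO2 (activated, excess), CH2Cl2, rt
Reagents that add atoms: none
Why: Heterogeneous oxidation of a benzylic alcohol with activated MnO2 stops at the aldehyde and leaves the chromene alkene intact.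

Step 8
Reactants: 13 1-(2,4,6-trihydroxyphenyl)ethan-1-one; 14 1-bromo-3-methylbut-2-ene (prenyl bromide, 2.1 equiv)
Product: 15 1-[2,4,6-trihydroxy-3,5-bis(3-methylbut-2-en-1-yl)phenyl]ethan-1-one
Conditions: 10% aq. KOH, 0 °C to rt
Reagents that add atoms: none
Why: C-alkylation of an acylphloroglucinol phenoxide should occur in water, where the solvated oxygens are shielded and the two equivalent ring carbons C3 and C5 attack the soft allylic bromide (SN2), so two equivalents install both prenyl groups.

Step 9
Reactants: 15 1-[2,4,6-trihydroxy-3,5-bis(3-methylbut-2-en-1-yl)phenyl]ethan-1-one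
Product: 16 1-[2-hydroxy-4,6-bis(methoxymethoxy)-3,5-bis(3-methylbut-2-en-1-yl)phenyl]ethan-1-one
Conditions: MOMCl (2.4 equiv), i-Pr2NEt, CH2Cl2, 0 °C to rt
Reagents that add atoms: chloromethyl methyl ether, COCCl
Why: O-alkylation (acetal formation) with MOMCl should take the C4 hydroxyl and one ortho hydroxyl, while the second ortho hydroxyl stays locked in a hydrogen bond to the acetyl carbonyl and remains free as the nucleophile later needed for ring C.

Step 10
Reactants: 16 1-[2-hydroxy-4,6-bis(methoxymethoxy)-3,5-bis(3-methylbut-2-en-1-yl)phenyl]ethan-1-one; 12 2,2-dimethyl-2H-chromene-7-carbaldehyde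
Product: 17 (E)-3-(2,2-dimethyl-2H-chromen-7-yl)-1-[2-hydroxy-4,6-bis(methoxymethoxy)-3,5-bis(3-methylbut-2-en-1-yl)phenyl]prop-2-en-1-one
Conditions: KOH, EtOH–H2O, rt
Reagents that add atoms: none
Why: Claisen–Schmidt condensation of the methyl ketone enolate with the non-enolizable aldehyde and E1cB dehydration should give the thermodynamically favoured E-enone, the MOM ethers, prenyl groups and chromene being inert to aqueous-alcoholic hydroxide.

Step 11
Reactants: 17 (E)-3-(2,2-dimethyl-2H-chromen-7-yl)-1-[2-hydroxy-4,6-bis(methoxymethoxy)-3,5-bis(3-methylbut-2-en-1-yl)phenyl]prop-2-en-1-one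
Product: 19 2-(2,2-dimethyl-2H-chromen-7-yl)-3-hydroxy-5,7-bis(methoxymethoxy)-6,8-bis(3-methylbut-2-en-1-yl)-4H-chromen-4-one, via trans-3-hydroxyflavanone 18 (not isolated)
Conditions: 30% aq. H2O2, 2 M aq. NaOH, MeOH–THF, 0 °C to rt
Reagents that add atoms: hydrogen peroxide, OO
Why: In the Algar–Flynn–Oyamada oxidation the 2'-phenoxide should close ring C by 6-endo oxa-Michael addition, the resulting enolate is hydroxylated at C3 by hydrogen peroxide to the thermodynamically preferred trans-3-hydroxyflavanone 18 (racemic), and further alkaline peroxide dehydrogenates C2–C3 to the flavonol, the nucleophilic oxidant leaving the electron-rich prenyl and chromene alkenes untouched.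

Step 12
Reactants: 19 2-(2,2-dimethyl-2H-chromen-7-yl)-3-hydroxy-5,7-bis(methoxymethoxy)-6,8-bis(3-methylbut-2-en-1-yl)-4H-chromen-4-one
Product: 20 target
Conditions: 3 M aq. HCl, MeOH, 50 °C, short reaction time
Reagents that add atoms: none
Why: Acid-catalysed methanolysis of the two MOM acetals, the C5 ether assisted by the peri carbonyl, should free both phenols under dilute acid that ortho-prenyl phenols and 2,2-dimethylchromenes normally tolerate for a short time.

**Compound list**
1 | 3,5-dioxocyclohexane-1-carboxylic acid | O=C(O)C1CC(=O)CC(=O)C1 | starting material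
2 | methyl 3-methoxy-5-oxocyclohex-3-ene-1-carboxylate (racemic) | COC(=O)C1CC(=O)C=C(OC)C1 | intermediate (not isolated)
3 | methyl 3,5-dioxocyclohexane-1-carboxylate | COC(=O)C1CC(=O)CC(=O)C1 | intermediate
4 | 3-methylbut-2-enal | CC(C)=CC=O | starting material
5 | methyl 4-(3-methylbut-2-en-1-ylidene)-3,5-dioxocyclohexane-1-carboxylate (racemic) | COC(=O)C1CC(=O)C(=CC=C(C)C)C(=O)C1 | intermediate (not isolated)
6 | methyl 2,2-dimethyl-5-oxo-5,6,7,8-tetrahydro-2H-chromene-7-carboxylate (racemic) | COC(=O)C1CC(=O)C2=C(C1)OC(C)(C)C=C2 | intermediate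
7 | methyl 5-hydroxy-2,2-dimethyl-5,6,7,8-tetrahydro-2H-chromene-7-carboxylate (cis and trans racemates) | COC(=O)C1CC(O)C2=C(C1)OC(C)(C)C=C2 | intermediate
8 | methyl 2,2-dimethyl-5-[(methylsulfonyl)oxy]-5,6,7,8-tetrahydro-2H-chromene-7-carboxylate (diastereomer mixture, racemic) | COC(=O)C1CC(OS(C)(=O)=O)C2=C(C1)OC(C)(C)C=C2 | intermediate (not isolated)
9 | methyl 2,2-dimethyl-7,8-dihydro-2H-chromene-7-carboxylate (racemic) | COC(=O)C1CC2=C(C=C1)C=CC(C)(C)O2 | intermediate
10 | methyl 2,2-dimethyl-2H-chromene-7-carboxylate | COC(=O)c1ccc2C=CC(C)(C)Oc2c1 | intermediate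
11 | (2,2-dimethyl-2H-chromen-7-yl)methanol | OCc1ccc2C=CC(C)(C)Oc2c1 | intermediate
12 | 2,2-dimethyl-2H-chromene-7-carbaldehyde | O=Cc1ccc2C=CC(C)(C)Oc2c1 | intermediate
13 | 1-(2,4,6-trihydroxyphenyl)ethan-1-one | CC(=O)c1c(O)cc(O)cc1O | starting material
14 | 1-bromo-3-methylbut-2-ene (prenyl bromide) | CC(C)=CCBr | starting material
15 | 1-[2,4,6-trihydroxy-3,5-bis(3-methylbut-2-en-1-yl)phenyl]ethan-1-one | CC(=O)c1c(O)c(CC=C(C)C)c(O)c(CC=C(C)C)c1O | intermediate
16 | 1-[2-hydroxy-4,6-bis(methoxymethoxy)-3,5-bis(3-methylbut-2-en-1-yl)phenyl]ethan-1-one | CC(=O)c1c(O)c(CC=C(C)C)c(OCOC)c(CC=C(C)C)c1OCOC | intermediate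
17 | (E)-3-(2,2-dimethyl-2H-chromen-7-yl)-1-[2-hydroxy-4,6-bis(methoxymethoxy)-3,5-bis(3-methylbut-2-en-1-yl)phenyl]prop-2-en-1-one | COCOc1c(CC=C(C)C)c(OCOC)c(CC=C(C)C)c(O)c1C(=O)/C=C/c1ccc2C=CC(C)(C)Oc2c1 | intermediate
18 | trans-2-(2,2-dimethyl-2H-chromen-7-yl)-3-hydroxy-5,7-bis(methoxymethoxy)-6,8-bis(3-methylbut-2-en-1-yl)-2,3-dihydro-4H-chromen-4-one (racemic; 2R,3R enantiomer drawn) | CC1(C)C=Cc2ccc(cc2O1)[C@@H]1[C@H](C(=O)c2c(OCOC)c(CC=C(C)C)c(OCOC)c(CC=C(C)C)c2O1)O | intermediate (not isolated)
19 | 2-(2,2-dimethyl-2H-chromen-7-yl)-3-hydroxy-5,7-bis(methoxymethoxy)-6,8-bis(3-methylbut-2-en-1-yl)-4H-chromen-4-one | COCOc1c(CC=C(C)C)c(OCOC)c(CC=C(C)C)c2oc(-c3ccc4C=CC(C)(C)Oc4c3)c(O)c(=O)c12 | intermediate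
20 | 2-(2,2-dimethyl-2H-chromen-7-yl)-3,5,7-trihydroxy-6,8-bis(3-methylbut-2-en-1-yl)-4H-chromen-4-one | CC(C)=CCc1c(O)c(CC=C(C)C)c2oc(-c3ccc4c(c3)OC(C)(C)C=C4)c(O)c(=O)c2c1O | target

**Step count and risks**
Total step count: 12. Longest linear sequence: 10 steps (steps 1 to 7, then 10 to 12); steps 8 and 9 form the ring A branch.

Steps most likely to fail:

1. Step 11. The phenoxide may attack the α-carbon of the oxidized enone (5-exo closure to an aurone) faster than it closes ring C, a pathway favoured when the C6' substituent twists the enone out of the plane of ring A. The fallback sets out from 17 and fixes ring C before any oxidation. NaOAc in refluxing EtOH should close 17 by oxa-Michael addition to the racemic flavanone 2-(2,2-dimethyl-2H-chromen-7-yl)-5,7-bis(methoxymethoxy)-6,8-bis(3-methylbut-2-en-1-yl)chroman-4-one F1. Its lithium enolate (LiN(SiMe3)2, THF, −78 °C) is hydroxylated with 2-(phenylsulfonyl)-3-phenyloxaziridine to the trans-3-hydroxyflavanone. The fallback comes back to the route at 18, here isolated, which alkaline H2O2 (the second stage of step 11) dehydrogenates to 19.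

2. Step 12. Protonation of the prenyl alkenes and capture of the tertiary cations by the neighbouring C5 or C7 hydroxyl (chroman formation), or addition of methanol across the ring D alkene, may compete with acetal cleavage. The fallback sets out from 15 and replaces acid-labile protection by allyl ethers removed with zerovalent palladium. Allyl bromide and K2CO3 in refluxing acetone should give 1-[2-hydroxy-4,6-bis(prop-2-en-1-yloxy)-3,5-bis(3-methylbut-2-en-1-yl)phenyl]ethan-1-one F2. Condensation with 12 as in step 10 gives the chalcone (E)-3-(2,2-dimethyl-2H-chromen-7-yl)-1-[2-hydroxy-4,6-bis(prop-2-en-1-yloxy)-3,5-bis(3-methylbut-2-en-1-yl)phenyl]prop-2-en-1-one F3. Oxidation as in step 11 gives 2-(2,2-dimethyl-2H-chromen-7-yl)-3-hydroxy-5,7-bis(prop-2-en-1-yloxy)-6,8-bis(3-methylbut-2-en-1-yl)-4H-chromen-4-one F4. Pd(PPh3)4 with morpholine in THF at rt then transfers both allyl groups to the amine under neutral conditions, and the fallback comes back to the route at 20.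

3. Step 3. Hydride addition to the deactivated vinylogous-ester carbonyl may be slow enough for ester reduction to compete, and ring D of the acid-labile allylic alcohol may open hydrolytically during isolation. The fallback sets out from 6 and removes the oxygen without passing through the alcohol. Kinetic deprotonation at C6 (LiN(SiMe3)2, THF, −78 °C) and trapping with PhNTf2 should give the dienyl triflate methyl 2,2-dimethyl-5-{[(trifluoromethyl)sulfonyl]oxy}-7,8-dihydro-2H-chromene-7-carboxylate F5. Palladium-catalysed formate reduction of the enol triflate (Pd(OAc)2, PPh3, HCO2H, Et3N, DMF, 60 °C) replaces the C–O bond by C–H, and the fallback comes back to the route at 9, which is aromatized as in step 5.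

**Further compounds**
F1 | step 11 | 2-(2,2-dimethyl-2H-chromen-7-yl)-5,7-bis(methoxymethoxy)-6,8-bis(3-methylbut-2-en-1-yl)chroman-4-one (racemic) | COCOc1c(CC=C(C)C)c(OCOC)c(CC=C(C)C)c2OC(CC(=O)c12)c1ccc2C=CC(C)(C)Oc2c1
F2 | step 12 | 1-[2-hydroxy-4,6-bis(prop-2-en-1-yloxy)-3,5-bis(3-methylbut-2-en-1-yl)phenyl]ethan-1-one | CC(=O)c1c(O)c(CC=C(C)C)c(OCC=C)c(CC=C(C)C)c1OCC=C
F3 | step 12 | (E)-3-(2,2-dimethyl-2H-chromen-7-yl)-1-[2-hydroxy-4,6-bis(prop-2-en-1-yloxy)-3,5-bis(3-methylbut-2-en-1-yl)phenyl]prop-2-en-1-one | C=CCOc1c(CC=C(C)C)c(OCC=C)c(CC=C(C)C)c(O)c1C(=O)/C=C/c1ccc2C=CC(C)(C)Oc2c1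
F4 | step 12 | 2-(2,2-dimethyl-2H-chromen-7-yl)-3-hydroxy-5,7-bis(prop-2-en-1-yloxy)-6,8-bis(3-methylbut-2-en-1-yl)-4H-chromen-4-one | C=CCOc1c(CC=C(C)C)c(OCC=C)c(CC=C(C)C)c2oc(-c3ccc4C=CC(C)(C)Oc4c3)c(O)c(=O)c12
F5 | step 3 | methyl 2,2-dimethyl-5-{[(trifluoromethyl)sulfonyl]oxy}-7,8-dihydro-2H-chromene-7-carboxylate (racemic) | COC(=O)C1CC2=C(C(OS(=O)(=O)C(F)(F)F)=C1)C=CC(C)(C)O2
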